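**Retrosynthetic overview**

- The strategy rests on C2, the only stereocentre: it is the β-carbon of the C2=C3–C4=O enone of ring C and carries the guaiacyl ring B through the C2–C1′ bond. That bond is therefore cut last, back to a flat, achiral 6-alkyl-5,7-bis(MOM)chromone 21 and arylboronic acid 26, with a chiral rhodium catalyst choosing the face.
- Ring C of the chromone is closed through O1–C2 by 6-endo oxa-Michael addition in an aryl ynone, itself made from salicylaldehyde 17 and an ethynyl Grignard reagent.
- Aldehyde 17 comes from ortho-formylation of phenol 15. Ring A of 15 (O5 / C6 chain / O7) is mirror-symmetric through the chain-bearing carbon (future C6) and the hydroxyl-bearing carbon (future C8a), so both ortho positions are the same and only the 6-alkyl series can form.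
- The C6–C1″ bond is made by lithiation between the two MOM ethers of a phloroglucinol-derived arene, transfer to copper and SN2 allylation with bromide 8. Bromide 8 is made from geranyl acetate (distal epoxide, selenide opening, selenoxide elimination to the E tertiary allylic alcohol).
- Ring order: ring A is bought (phloroglucinol), ring C is closed second, ring B is attached last, then the acetals and the silyl ether are removed.

Key step: step 17

Assumption: the (S)-configured biaryl bisphosphine is taken to deliver the aryl group to the chromone face that gives (2S), by analogy with its known sense on cyclic enones (worked through the CIP priorities at C2); if the sense proved opposite, the (R)-ligand would be used with no other change. Compounds 2, 3, 4 and 18 are racemic, and their stereocentres disappear later.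

**Route**

Step 1
Reactants: 1 geranyl acetate
Product: 2 6,7-epoxygeranyl acetate (racemic)
Conditions: mCPBA (1.05 equiv), NaHCO3, CH2Cl2, 0 °C
Reagents that add atoms: mCPBA O=C(OO)c1cccc(Cl)c1
Why: Prilezhaev epoxidation should take the electron-rich distal 6,7-alkene, because the 2,3-alkene is deactivated by the allylic acetate.

Step 2
Reactants: 2 6,7-epoxygeranyl acetate
Product: 3 (2E)-7-hydroxy-3,7-dimethyl-6-(phenylselanyl)oct-2-en-1-yl acetate (racemic)
Conditions: PhSeSePh (0.55 equiv), NaBH4 (1.2 equiv), EtOH, 0 °C → rt; then 2, rt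
Reagents that add atoms: diphenyl diselenide c1ccc([Se][Se]c2ccccc2)cc1
Why: The borate-complexed selenolate (Sharpless selenide opening) should attack the less hindered secondary epoxide carbon C6 by SN2 and is weakly basic enough to leave the allylic acetate in place at room temperature.

Step 3
Reactants: 3 hydroxy selenide
Product: 5 (2E,5E)-7-hydroxy-3,7-dimethylocta-2,5-dien-1-yl acetate, via selenoxide 4 (not isolated)
Conditions: H2O2 (30 % aq., 3 equiv), pyridine, THF, 0 °C → rt
Reagents that add atoms: none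
Why: Oxidation to the selenoxide and spontaneous syn-elimination (Sharpless–Lauer allylic alcohol synthesis) can only remove a C5 hydrogen, since C7 has none, and the cyclic five-membered transition state should give the E 5,6-alkene.

Step 4
Reactants: 5 (2E,5E)-7-hydroxy-3,7-dimethylocta-2,5-dien-1-yl acetate
Product: 6 (2E,5E)-3,7-dimethyl-7-(triethylsilyloxy)octa-2,5-dien-1-yl acetate
Conditions: TESOTf (1.2 equiv), 2,6-lutidine, CH2Cl2, −78 → 0 °C
Reagents that add atoms: triethylsilyl triflate CC[Si](CC)(CC)OS(=O)(=O)C(F)(F)F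
Why: A silyl triflate with a hindered pyridine base is the standard way to silylate a tertiary alcohol, and it leaves the acetate and both alkenes untouched.

Step 5
Reactants: 6 TES-protected acetate
Product: 7 (2E,5E)-3,7-dimethyl-7-(triethylsilyloxy)octa-2,5-dien-1-ol
Conditions: K2CO3 (0.2 equiv), MeOH, 0 °C → rt
Reagents that add atoms: none
Why: Base-catalysed methanolysis removes the primary acetate, while a tertiary alkyl triethylsilyl ether is inert to carbonate in methanol.

Step 6
Reactants: 7 allylic alcohol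
Product: 8 (2E,5E)-7-(triethylsilyloxy)-3,7-dimethylocta-2,5-dien-1-yl bromide
Conditions: CBr4 (1.2 equiv), PPh3 (1.25 equiv), CH2Cl2, 0 °C; used at once
Reagents that add atoms: carbon tetrabromide BrC(Br)(Br)Br
Why: The Appel reaction converts the primary allylic alcohol to the bromide by SN2 under neutral conditions, so the acid-labile tertiary allylic silyl ether and the E 2,3-alkene should be kept.

Step 7
Reactants: 9 phloroglucinol
Product: 10 5-(triisopropylsilyloxy)benzene-1,3-diol
Conditions: TIPSCl (1.0 equiv), imidazole (1.2 equiv), phloroglucinol in threefold excess, DMF, 0 °C → rt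
Reagents that add atoms: triisopropylsilyl chloride CC(C)[Si](Cl)(C(C)C)C(C)C
Why: Statistical mono-silylation of the C3-symmetric triol with a bulky silyl chloride is favoured by excess triol, which is removed by aqueous washing.

Step 8
Reactants: 10 5-(triisopropylsilyloxy)benzene-1,3-diol
Product: 11 [3,5-bis(methoxymethoxy)phenoxy]triisopropylsilane
Conditions: MOMCl (3 equiv), i-Pr2NEt (4 equiv), CH2Cl2, 0 °C → rt
Reagents that add atoms: chloromethyl methyl ether COCCl
Why: O-Alkylation of the two phenols with MOMCl under amine base installs the two lithiation-directing acetals without silyl migration.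

Step 9
Reactants: 11 [3,5-bis(methoxymethoxy)phenoxy]triisopropylsilane, 8 allylic bromide
Product: 14 triisopropylsilyl ether of 3,5-bis(methoxymethoxy)-4-[(2E,5E)-3,7-dimethyl-7-(triethylsilyloxy)octa-2,5-dien-1-yl]phenol, via aryllithium 12 (not isolated), via arylcopper 13 (not isolated)
Conditions: n-BuLi (1.1 equiv), THF, 0 °C, 1 h; CuBr·SMe2 (1.1 equiv), −78 → −40 °C; 8 (1.1 equiv), −78 → 0 °C
Reagents that add atoms: none
Why: Directed ortho-metalation should occur only at the carbon flanked by both MOM ethers (the positions next to the bulky, non-coordinating OTIPS are disfavoured), and the derived arylcopper should displace the primary allylic bromide by SN2 with retention of both E alkenes, because SN2′ attack would have to form a quaternary carbon next to a 2,6-disubstituted arene.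

Step 10
Reactants: 14 C4-alkylated silyl ether
Product: 15 3,5-bis(methoxymethoxy)-4-[(2E,5E)-3,7-dimethyl-7-(triethylsilyloxy)octa-2,5-dien-1-yl]phenol
Conditions: Bu4NF (1.05 equiv), THF, −20 → 0 °C, short reaction time; aq. NH4Cl
Reagents that add atoms: none
Why: Fluoride desilylation is much faster at the aryl silyl ether (phenoxide leaving group) than at the hindered tertiary alkyl triethylsilyl ether, so one equivalent of fluoride should free only the phenol.

Step 11
Reactants: 15 symmetric phenol
Product: 17 2-hydroxy-4,6-bis(methoxymethoxy)-5-[(2E,5E)-3,7-dimethyl-7-(triethylsilyloxy)octa-2,5-dien-1-yl]benzaldehyde, via ortho-hydroxymethyl phenoxide 16 (not isolated)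
Conditions: MgCl2 (2 equiv), Et3N (4 equiv), (CH2O)n (6 equiv), MeCN, 80 °C; pH 5 buffer work-up
Reagents that add atoms: formaldehyde (as paraformaldehyde) C=O
Why: In the Casnati–Skattebøl ortho-formylation the magnesium phenoxide delivers formaldehyde to the ortho carbon through a chelate and a second formaldehyde oxidises the salicyl alkoxide by hydride transfer, and since both ortho positions of 15 are equivalent by symmetry only this aldehyde can form.

Step 12
Reactants: 17 salicylaldehyde
Product: 18 1-{2-hydroxy-4,6-bis(methoxymethoxy)-5-[(2E,5E)-3,7-dimethyl-7-(triethylsilyloxy)octa-2,5-dien-1-yl]phenyl}prop-2-yn-1-ol (racemic)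
Conditions: HC≡CMgBr (3 equiv), THF, 0 °C → rt; aq. NH4Cl
Reagents that add atoms: ethynylmagnesium bromide C#C[Mg]Br
Why: Grignard 1,2-addition to the aldehyde proceeds after the first equivalent has deprotonated the phenol, and the acetals, silyl ether and alkenes are inert to the reagent.

Step 13
Reactants: 18 propargylic alcohol
Product: 19 1-{2-hydroxy-4,6-bis(methoxymethoxy)-5-[(2E,5E)-3,7-dimethyl-7-(triethylsilyloxy)octa-2,5-dien-1-yl]phenyl}prop-2-yn-1-one
Conditions: MnO2 (activated, excess), CH2Cl2, rt; crude used directly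
Reagents that add atoms: none
Why: MnO2 oxidises the doubly activated (benzylic and propargylic) secondary alcohol selectively and does not touch the isolated alkenes or the tertiary silyl ether.

Step 14
Reactants: 19 aryl ynone
Product: 21 5,7-bis(methoxymethoxy)-6-[(2E,5E)-3,7-dimethyl-7-(triethylsilyloxy)octa-2,5-dien-1-yl]-4H-chromen-4-one, via enaminone 20 (not isolated)
Conditions: Et2NH (3 equiv), EtOH, rt → 50 °C
Reagents that add atoms: none
Why: Aza-Michael addition of the amine gives the E enaminone, in which the phenol can only add at the β-carbon (oxa-Michael addition–elimination of the amine), so the ring closes 6-endo to the chromone and the 5-exo aurone-type pathway is avoided.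

Step 15
Reactants: 22 4-bromo-2-methoxyphenol
Product: 23 4-bromo-2-methoxy-1-(methoxymethoxy)benzene
Conditions: MOMCl (1.5 equiv), i-Pr2NEt (2 equiv), CH2Cl2, 0 °C → rt
Reagents that add atoms: chloromethyl methyl ether COCCl
Why: Routine O-alkylation of the phenol gives an acetal that survives organolithium chemistry and the later rhodium step.

Step 16
Reactants: 23 4-bromo-2-methoxy-1-(methoxymethoxy)benzene
Product: 26 3-methoxy-4-(methoxymethoxy)phenylboronic acid, via aryllithium 24 (not isolated), via lithium triisopropoxyborate 25 (not isolated)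
Conditions: n-BuLi (1.1 equiv), THF, −78 °C; B(Oi-Pr)3 (1.5 equiv), −78 °C → rt; aq. NH4Cl (pH about 6)
Reagents that add atoms: triisopropyl borate CC(C)OB(OC(C)C)OC(C)C; water O
Why: Bromine–lithium exchange at −78 °C is faster than any ortho-deprotonation, and trapping with the borate followed by near-neutral hydrolysis gives the boronic acid with the MOM ether intact.

Step 17
Reactants: 21 6-alkyl-5,7-bis(methoxymethoxy)chromone, 26 3-methoxy-4-(methoxymethoxy)phenylboronic acid
Product: 27 (2S)-2-[3-methoxy-4-(methoxymethoxy)phenyl]-5,7-bis(methoxymethoxy)-6-[(2E,5E)-3,7-dimethyl-7-(triethylsilyloxy)octa-2,5-dien-1-yl]chroman-4-one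
Conditions: [RhOH(cod)]2 (2.5 mol %), (S)-MeO-F12-BIPHEP [(S)-2,2′-bis[bis(3,4,5-trifluorophenyl)phosphino]-6,6′-dimethoxy-1,1′-biphenyl] (6 mol %), 26 (2.5 equiv), toluene–H2O (20:1), 35 °C
Reagents that add atoms: none
Why: The aryl group passes from boron to the hydroxo complex of monovalent rhodium, the chromone C2=C3 bond binds, migratory insertion places the aryl group on C2, and the resulting oxa-π-allyl rhodium enolate is protonated by water to release the flavanone and return the Rh–OH species. The closest known reaction type is the Hayashi–Miyaura asymmetric 1,4-addition of arylboronic acids to chromones, including 5,7-dioxygenated ones. No ring is closed: the C2–C1′ bond is formed on the existing pyranone ring C. The new stereocentre C2 is controlled only by the chiral bisphosphine on rhodium, which shields one face of the planar, s-trans-locked enone, and the (S)-ligand is expected to give (2S). The step needs enantioface selectivity, 1,4- over 1,2-addition and chemoselectivity over the side-chain alkenes; the enone is the only activated alkene, the electron-poor ligand speeds up insertion into the electron-rich chromone, and excess boronic acid covers protodeboronation. Making the stereocentre by C–C bond formation with O5 still protected avoids the reversible chalcone ring opening that erodes flavanone configuration.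

Step 18
Reactants: 27 fully protected (2S)-flavanone
Product: 29 (2S)-5,7-dihydroxy-2-(4-hydroxy-3-methoxyphenyl)-6-[(2E,5E)-3,7-dimethyl-7-(triethylsilyloxy)octa-2,5-dien-1-yl]chroman-4-one, via tris(trimethylsilyl) aryl ether 28 (not isolated)
Conditions: TMSOTf (8 equiv), 2,2′-bipyridyl (12 equiv), MeCN, 0 °C → rt; then H2O, rt
Reagents that add atoms: none
Why: The silyl triflate–bipyridyl pair cleaves aromatic MOM ethers by silyl transfer to the aryl oxygen and capture of the methoxymethyl cation by the pyridine nitrogen, and water then hydrolyses the aryl trimethylsilyl ethers, so no free Brønsted acid or base is present to ionise the tertiary allylic ether or epimerise C2.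

Step 19
Reactants: 29 triphenol with side-chain silyl ether
Product: 30 Tomentodiplacone B
Conditions: HF·pyridine, pyridine, THF, 0 °C → rt
Reagents that add atoms: none
Why: Buffered fluoride desilylation removes the tertiary triethylsilyl ether under mildly acidic, non-basic conditions, which should leave the tertiary allylic alcohol, the phenols and the C2 configuration of the 5-hydroxyflavanone unchanged.

**Compound list**

1 | geranyl acetate | CC(=O)OC/C=C(\C)CCC=C(C)C | starting material
2 | 6,7-epoxygeranyl acetate (racemic) | CC(=O)OC/C=C(\C)CCC1OC1(C)C | intermediate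
3 | (2E)-7-hydroxy-3,7-dimethyl-6-(phenylselanyl)oct-2-en-1-yl acetate (racemic) | CC(=O)OC/C=C(\C)CCC([Se]c1ccccc1)C(C)(C)O | intermediate
4 | selenoxide of 3 | CC(=O)OC/C=C(\C)CCC([Se](=O)c1ccccc1)C(C)(C)O | intermediate (not isolated)
5 | (2E,5E)-7-hydroxy-3,7-dimethylocta-2,5-dien-1-yl acetate | CC(=O)OC/C=C(\C)C/C=C/C(C)(C)O | intermediate
6 | (2E,5E)-3,7-dimethyl-7-(triethylsilyloxy)octa-2,5-dien-1-yl acetate | CC(=O)OC/C=C(\C)C/C=C/C(C)(C)O[Si](CC)(CC)CC | intermediate
7 | (2E,5E)-3,7-dimethyl-7-(triethylsilyloxy)octa-2,5-dien-1-ol | OC/C=C(\C)C/C=C/C(C)(C)O[Si](CC)(CC)CC | intermediate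
8 | (2E,5E)-7-(triethylsilyloxy)-3,7-dimethylocta-2,5-dien-1-yl bromide | BrC/C=C(\C)C/C=C/C(C)(C)O[Si](CC)(CC)CC | intermediate
9 | phloroglucinol | Oc1cc(O)cc(O)c1 | starting material
10 | 5-(triisopropylsilyloxy)benzene-1,3-diol | Oc1cc(O)cc(O[Si](C(C)C)(C(C)C)C(C)C)c1 | intermediate
11 | [3,5-bis(methoxymethoxy)phenoxy]triisopropylsilane | COCOc1cc(O[Si](C(C)C)(C(C)C)C(C)C)cc(OCOC)c1 | intermediate
12 | 2,6-bis(methoxymethoxy)-4-(triisopropylsilyloxy)phenyllithium | [Li]c1c(OCOC)cc(O[Si](C(C)C)(C(C)C)C(C)C)cc1OCOC | intermediate (not isolated)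
13 | 2,6-bis(methoxymethoxy)-4-(triisopropylsilyloxy)phenylcopper | [Cu]c1c(OCOC)cc(O[Si](C(C)C)(C(C)C)C(C)C)cc1OCOC | intermediate (not isolated)
14 | triisopropylsilyl ether of 3,5-bis(methoxymethoxy)-4-[(2E,5E)-3,7-dimethyl-7-(triethylsilyloxy)octa-2,5-dien-1-yl]phenol | COCOc1cc(O[Si](C(C)C)(C(C)C)C(C)C)cc(OCOC)c1C/C=C(\C)C/C=C/C(C)(C)O[Si](CC)(CC)CC | intermediate
15 | 3,5-bis(methoxymethoxy)-4-[(2E,5E)-3,7-dimethyl-7-(triethylsilyloxy)octa-2,5-dien-1-yl]phenol | COCOc1cc(O)cc(OCOC)c1C/C=C(\C)C/C=C/C(C)(C)O[Si](CC)(CC)CC | intermediate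
16 | 2-(hydroxymethyl) derivative of 15 (present as its magnesium phenoxide) | OCc1c(O)cc(OCOC)c(C/C=C(\C)C/C=C/C(C)(C)O[Si](CC)(CC)CC)c1OCOC | intermediate (not isolated)
17 | 2-hydroxy-4,6-bis(methoxymethoxy)-5-[(2E,5E)-3,7-dimethyl-7-(triethylsilyloxy)octa-2,5-dien-1-yl]benzaldehyde | O=Cc1c(O)cc(OCOC)c(C/C=C(\C)C/C=C/C(C)(C)O[Si](CC)(CC)CC)c1OCOC | intermediate
18 | 1-aryl-prop-2-yn-1-ol from 17 (racemic) | C#CC(O)c1c(O)cc(OCOC)c(C/C=C(\C)C/C=C/C(C)(C)O[Si](CC)(CC)CC)c1OCOC | intermediate
19 | 1-aryl-prop-2-yn-1-one (aryl ynone) | C#CC(=O)c1c(O)cc(OCOC)c(C/C=C(\C)C/C=C/C(C)(C)O[Si](CC)(CC)CC)c1OCOC | intermediate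
20 | (E)-3-(diethylamino)-1-aryl-prop-2-en-1-one (enaminone) | CCN(CC)/C=C/C(=O)c1c(O)cc(OCOC)c(C/C=C(\C)C/C=C/C(C)(C)O[Si](CC)(CC)CC)c1OCOC | intermediate (not isolated)
21 | 5,7-bis(methoxymethoxy)-6-[(2E,5E)-3,7-dimethyl-7-(triethylsilyloxy)octa-2,5-dien-1-yl]-4H-chromen-4-one | O=c1ccoc2cc(OCOC)c(C/C=C(\C)C/C=C/C(C)(C)O[Si](CC)(CC)CC)c(OCOC)c12 | intermediate
22 | 4-bromo-2-methoxyphenol | COc1cc(Br)ccc1O | starting material
23 | 4-bromo-2-methoxy-1-(methoxymethoxy)benzene | COCOc1ccc(Br)cc1OC | intermediate
24 | 3-methoxy-4-(methoxymethoxy)phenyllithium | [Li]c1ccc(OCOC)c(OC)c1 | intermediate (not isolated)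
25 | lithium triisopropoxy[3-methoxy-4-(methoxymethoxy)phenyl]borate | [Li+].COCOc1ccc([B-](OC(C)C)(OC(C)C)OC(C)C)cc1OC | intermediate (not isolated)
26 | 3-methoxy-4-(methoxymethoxy)phenylboronic acid | COCOc1ccc(B(O)O)cc1OC | intermediate
27 | (2S)-2-[3-methoxy-4-(methoxymethoxy)phenyl]-5,7-bis(methoxymethoxy)-6-[(2E,5E)-3,7-dimethyl-7-(triethylsilyloxy)octa-2,5-dien-1-yl]chroman-4-one | COc1cc([C@@H]2CC(=O)c3c(cc(OCOC)c(C/C=C(\C)C/C=C/C(C)(C)O[Si](CC)(CC)CC)c3OCOC)O2)ccc1OCOC | intermediate
28 | 5,7,4′-tris(trimethylsilyl) ether of 29 | COc1cc([C@@H]2CC(=O)c3c(cc(O[Si](C)(C)C)c(C/C=C(\C)C/C=C/C(C)(C)O[Si](CC)(CC)CC)c3O[Si](C)(C)C)O2)ccc1O[Si](C)(C)C | intermediate (not isolated)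
29 | (2S)-5,7-dihydroxy-2-(4-hydroxy-3-methoxyphenyl)-6-[(2E,5E)-3,7-dimethyl-7-(triethylsilyloxy)octa-2,5-dien-1-yl]chroman-4-one | COc1cc([C@@H]2CC(=O)c3c(cc(O)c(C/C=C(\C)C/C=C/C(C)(C)O[Si](CC)(CC)CC)c3O)O2)ccc1O | intermediate
30 | Tomentodiplacone B, (2S)-5,7-dihydroxy-2-(4-hydroxy-3-methoxyphenyl)-6-[(2E,5E)-7-hydroxy-3,7-dimethylocta-2,5-dien-1-yl]chroman-4-one | COc1cc([C@@H]2CC(=O)c3c(cc(O)c(C/C=C(\C)C/C=C/C(C)(C)O)c3O)O2)ccc1O | target

**Totals**

Total step count: 19. Longest linear sequence: 15 steps (steps 1–6, 9–14 and 17–19, from geranyl acetate).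

**Steps most likely to fail**

1. Step 17 (asymmetric arylation). What may go wrong: slow insertion into the electron-rich, 5-O-substituted chromone while the electron-rich boronic acid protodeboronates, or poor facial discrimination. The fallback closes ring C by C–O bond formation and separates the enantiomers instead of inducing one. It sets out from aldehyde 17. MeMgBr (3 equiv, THF, 0 °C) should give the 1-aryl-ethanol F1, and MnO2 in CH2Cl2 the 2-hydroxyacetophenone F2. Claisen–Schmidt condensation (KOH, EtOH–H2O, rt) with 3-methoxy-4-(methoxymethoxy)benzaldehyde F3 (from vanillin, MOMCl, i-Pr2NEt) should give the E 2′-hydroxychalcone F4. NaOAc in refluxing EtOH isomerises F4 by oxa-Michael closure of the free 2′-hydroxyl to the racemic protected flavanone F5. Preparative HPLC on a polysaccharide chiral stationary phase then separates the (2S)-enantiomer, which is compound 27, from the (2R)-enantiomer F6, which can be recycled through F4 with base. The fallback comes back to the route at 27.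

2. Step 18 (acetal cleavage on the finished flavanone). What may go wrong: silyl-triflate activation of the C4 carbonyl opening the pyranone at the β-aryloxy ketone, with loss of the C2 configuration on re-closure, or incomplete cleavage of the hindered 7-O acetal forcing long exposure. The fallback moves the acetal cleavage in front of the stereocentre, so the endgame is fluoride only. It sets out from chromone 21. TMSOTf/2,2′-bipyridyl in MeCN, then H2O, should give the 5,7-dihydroxychromone F12, and TBSOTf/2,6-lutidine in CH2Cl2 the 5,7-bis(tert-butyldimethylsilyl) chromone F13. In parallel, bromophenol 22 is silylated (TBSCl, imidazole, DMF) to aryl bromide F14 and converted (n-BuLi, B(Oi-Pr)3, aq. NH4Cl) to 4-(tert-butyldimethylsilyloxy)-3-methoxyphenylboronic acid F15. The rhodium-catalysed addition of F15 to F13 under the step 17 conditions should give the all-silyl (2S)-flavanone F16. Buffered fluoride (Bu4NF–AcOH in THF at 0 °C, then HF·pyridine if the tertiary silyl ether lingers) removes all four silyl groups. The fallback comes back to the route at target 30.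

3. Step 9 (aryl copper allylation). What may go wrong: decomposition of the functionalised allylic bromide 8 by ionisation or elimination before it couples, incomplete lithiation, or loss of regiocontrol through SN2′ attack. The fallback couples a robust bromide first and oxidises the side chain afterwards. It sets out from arene 11. The same lithiation and CuBr·SMe2 transfer (through 12 and 13), but with commercial geranyl bromide, should give the 4-geranyl arene F7. mCPBA (1.0 equiv, CH2Cl2, −20 °C) should epoxidise the distal alkene, the proximal one being shielded by the 2,6-bis(MOM)aryl group, to give epoxide F8. PhSeSePh/NaBH4 in EtOH opens F8 to hydroxy selenide F9. H2O2/pyridine in THF oxidises F9 to selenoxide F10, which eliminates to the E tertiary allylic alcohol F11. TESOTf/2,6-lutidine then silylates F11. The fallback comes back to the route at 14.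

**Further compounds**

F1 | step 17 | 1-{2-hydroxy-4,6-bis(methoxymethoxy)-5-[(2E,5E)-3,7-dimethyl-7-(triethylsilyloxy)octa-2,5-dien-1-yl]phenyl}ethanol (racemic) | CC(O)c1c(O)cc(OCOC)c(C/C=C(\C)C/C=C/C(C)(C)O[Si](CC)(CC)CC)c1OCOC
F2 | step 17 | 1-{2-hydroxy-4,6-bis(methoxymethoxy)-5-[(2E,5E)-3,7-dimethyl-7-(triethylsilyloxy)octa-2,5-dien-1-yl]phenyl}ethanone | CC(=O)c1c(O)cc(OCOC)c(C/C=C(\C)C/C=C/C(C)(C)O[Si](CC)(CC)CC)c1OCOC
F3 | step 17 | 3-methoxy-4-(methoxymethoxy)benzaldehyde | COCOc1ccc(C=O)cc1OC
F4 | step 17 | (E)-2′-hydroxy-4′,6′-bis(methoxymethoxy)-5′-alkyl-3-methoxy-4-(methoxymethoxy)chalcone | COCOc1ccc(/C=C/C(=O)c2c(O)cc(OCOC)c(C/C=C(\C)C/C=C/C(C)(C)O[Si](CC)(CC)CC)c2OCOC)cc1OC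
F5 | step 17 | racemic form of protected flavanone 27 | COc1cc(C2CC(=O)c3c(cc(OCOC)c(C/C=C(\C)C/C=C/C(C)(C)O[Si](CC)(CC)CC)c3OCOC)O2)ccc1OCOC
F6 | step 17 | (2R)-enantiomer of 27 | COc1cc([C@H]2CC(=O)c3c(cc(OCOC)c(C/C=C(\C)C/C=C/C(C)(C)O[Si](CC)(CC)CC)c3OCOC)O2)ccc1OCOC
F7 | step 9 | triisopropylsilyl ether of 4-geranyl-3,5-bis(methoxymethoxy)phenol | COCOc1cc(O[Si](C(C)C)(C(C)C)C(C)C)cc(OCOC)c1C/C=C(\C)CCC=C(C)C
F8 | step 9 | 6,7-epoxide of F7 (racemic) | COCOc1cc(O[Si](C(C)C)(C(C)C)C(C)C)cc(OCOC)c1C/C=C(\C)CCC2OC2(C)C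
F9 | step 9 | 7-hydroxy-6-(phenylselanyl) derivative of F7 (racemic) | COCOc1cc(O[Si](C(C)C)(C(C)C)C(C)C)cc(OCOC)c1C/C=C(\C)CCC([Se]c2ccccc2)C(C)(C)O
F10 | step 9 | selenoxide of F9 | COCOc1cc(O[Si](C(C)C)(C(C)C)C(C)C)cc(OCOC)c1C/C=C(\C)CCC([Se](=O)c2ccccc2)C(C)(C)O
F11 | step 9 | triisopropylsilyl ether of 4-[(2E,5E)-7-hydroxy-3,7-dimethylocta-2,5-dien-1-yl]-3,5-bis(methoxymethoxy)phenol | COCOc1cc(O[Si](C(C)C)(C(C)C)C(C)C)cc(OCOC)c1C/C=C(\C)C/C=C/C(C)(C)O
F12 | step 18 | 5,7-dihydroxy-6-[(2E,5E)-3,7-dimethyl-7-(triethylsilyloxy)octa-2,5-dien-1-yl]-4H-chromen-4-one | O=c1ccoc2cc(O)c(C/C=C(\C)C/C=C/C(C)(C)O[Si](CC)(CC)CC)c(O)c12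
F13 | step 18 | 5,7-bis(tert-butyldimethylsilyloxy)-6-[(2E,5E)-3,7-dimethyl-7-(triethylsilyloxy)octa-2,5-dien-1-yl]-4H-chromen-4-one | O=c1ccoc2cc(O[Si](C)(C)C(C)(C)C)c(C/C=C(\C)C/C=C/C(C)(C)O[Si](CC)(CC)CC)c(O[Si](C)(C)C(C)(C)C)c12
F14 | step 18 | (4-bromo-2-methoxyphenoxy)(tert-butyl)dimethylsilane | COc1cc(Br)ccc1O[Si](C)(C)C(C)(C)C
F15 | step 18 | 4-(tert-butyldimethylsilyloxy)-3-methoxyphenylboronic acid | COc1cc(B(O)O)ccc1O[Si](C)(C)C(C)(C)C
F16 | step 18 | (2S)-5,7-bis(tert-butyldimethylsilyloxy)-2-[4-(tert-butyldimethylsilyloxy)-3-methoxyphenyl]-6-[(2E,5E)-3,7-dimethyl-7-(triethylsilyloxy)octa-2,5-dien-1-yl]chroman-4-one | COc1cc([C@@H]2CC(=O)c3c(cc(O[Si](C)(C)C(C)(C)C)c(C/C=C(\C)C/C=C/C(C)(C)O[Si](CC)(CC)CC)c3O[Si](C)(C)C(C)(C)C)O2)ccc1O[Si](C)(C)C(C)(C)C
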